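## Analysis of the target

Guajadial D (18) is a spiro compound. Ring C is the dihydropyran of a chroman (O1, C2, C3, C4, C4a, C8a) whose benzo ring is a 5,7-dihydroxy-6,8-diformyl arene. C2 of the chroman is also C2' of a hexahydronaphthalene made of ring B (cyclohexene, C1'=C8a') and ring A (cyclohexane, methyl on C5', isopropyl on C8').

There are five stereocentres: C4 (S, doubly benzylic, phenyl), the spiro carbon C2 (S), C4a' (R), C5' (R) and C8' (S). Across ring C the alkenyl arm C1' is trans to phenyl and the methylene arm C3' is cis to it. On ring A the methyl is cis to the ring B bond C4a'–C4' and trans to isopropyl. On ring B the ring C oxygen is cis to the ring A bond C4a'–C5'.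

The sensitive groups are two aryl aldehydes, two acidic hydrogen-bonded phenols, a trisubstituted alkene and the C2–O1 bond. That bond is a tertiary allylic aryl ether whose aryloxide becomes a good leaving group once the formyl groups are present, so strong Lewis acids threaten ring opening or epimerisation at C2.

The difficulty is the quaternary spiro centre, which must be set relative to C4 and to three centres in a carbocycle that keeps no functional handle except one alkene.

The strategy rests on one reading of the structure. C2 carries one oxygen and three carbons, so it is the carbon of an oxocarbenium ion. Its neighbour C1' is a vinyl CH doubly bonded to C8a', and C8a' is bonded to C8', which bears the isopropyl group. An oxocarbenium ion, an alkyne (C1'≡C8a') and a prenyl alkene (C8'=CMe2) therefore lie in line, and ring A with its C5' methyl centre maps onto citronellal.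

## Retrosynthetic reasoning

**18 to 17 (two O–CH3 bonds).** The phenols are carried as methyl ethers because they must survive a Grignard reagent, carbonate in methanol and SnCl4. They are cut last by thiolate, which attacks the methyl carbon. A chelating boron or aluminium halide is avoided: held between the C8 formyl oxygen and O1 it would ionise the tertiary allylic C2–O1 bond sooner than it would cleave a methyl ether.

**17 to 15 (two aryl C–CHO bonds).** C6 and C8 are the only free arene positions and each is flanked by two oxygens. A double Rieche formylation adds both aldehydes in one step, late, so that no aldehyde has to pass through the organometallic and cationic steps.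

**15 to 14 (C–H from C–Cl).** The isopropyl group is traced back to a 2-chloropropan-2-yl group. The chloride is the record of how the cascade ends and is removed by a radical chain that touches no stereocentre.

**14 to 9 (O1–C2, C2–C1' and C8a'–C8').** All three bonds are cut at once, which opens rings C, B and A and leaves the acyclic keto-phenol 9. Forward, the ketone and phenol give a chromanyl oxocarbenium ion, the alkyne CH terminus closes ring B, and the resulting vinyl cation is taken by the prenyl CH to close ring A. This is the only set of cuts that turns the whole carbocycle into a chain made from a terpene aldehyde, and it places the alkene where it must be because it is born from the alkyne. Two stereocentres (C2 and C8') are created under control of C4, C4a' and C5'.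

**9 to 8 (C≡C from CHO).** The alkyne is the one-carbon homologue of an aldehyde. This keeps the C4a' centre as the α-carbon of an aldehyde, where catalysis can set it.

**8 to 6 and 7 (C4a'–C4' bond).** Cutting between the aldehyde α-carbon and the chain to the ketone gives (R)-citronellal (7) and vinyl ketone 6. Forward this is an enamine-catalysed Michael addition in which the catalyst sets C4a', while C5' comes unchanged from 7.

**6 to 4 to 3 (acyl–vinyl bond, then the lactone C–O bond).** The vinyl ketone is made from Weinreb amide 4, which is the ring-opened form of lactone 3. Opening the lactone sets the phenol free for later use in ring C.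

**3 to 1 and 2 (C4–phenyl bond).** The benzylic centre comes from an asymmetric conjugate addition of phenylboronic acid (2) to 5,7-dimethoxycoumarin (1). The stereocentre that later directs the spiro centre is thus set first, by a catalytic reaction known for coumarins.

## Alternatives that were turned down

**Alternative 1:** The arene–C4 and O1–C2 bonds are cut to 3,5-dimethoxyphenol and a bicyclic dienal A2 that already holds rings A and B; the C4–phenyl bond is made afterwards. Forward, an ammonium acetate salt condenses the phenol ortho carbon with the aldehyde, water is lost to a quinone-methide-type trienone, and oxa-6π electrocyclisation gives spiro 2H-chromene A1.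
- For it: the annulation is a known, mild, convergent reaction that needs no Lewis acid and leaves the C1'=C8a' alkene alone. On precedent for the key step it is stronger than the chosen cascade.
- Against it: the spiro centre would come from a reversible electrocyclisation biased only by C4a', three bonds away, so a mixture near equilibrium is expected.
- Against it: phenyl would then have to be added to C4 of A1, an unpolarised styrene-type alkene, with 1,3-induction from a spiro centre whose two arms (CH= and CH2) differ little, and with a second alkene present.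
- Against it: A2 is itself a stereodefined cadinane with three stereocentres and needs its own multistep synthesis.
- Comparison: the chosen route builds rings A and B in the key step from a chain that takes five steps to make, and it sets C4 first so that it can direct C2 rather than the reverse.

**Alternative 2:** The C2–C3 bond is cut and ring B is treated as a phenol. Precursor A4 is a tetralin catechol mono-aryl ether with an (S)-2,2-diarylethyl mesylate. Forward, Cs2CO3 gives the phenolate, whose aryloxy-bearing ortho carbon displaces the primary mesylate to close ring C and give the dearomatised cyclohexa-2,4-dienone A3.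
- For it: the quaternary carbon is made by substitution at a primary carbon, C-alkylation is favoured by ring size (O-alkylation would need an eight-membered ring), and no Lewis acid is used. As a single bond-forming event it is more reliable than the chosen cascade.
- Against it: A3 has ring B at the wrong oxidation level. The C1' carbonyl must become the C1'=C8a' alkene, the C3'=C4' and C4a'=C8a' alkenes must be reduced, and C4a' would be created late on a flat dienone without control.
- Against it: ortho-quinol-type dienones dimerise and rearomatise with loss of the aryloxide.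
- Against it: the hindered diaryl ether and the trans-disubstituted tetralin need separate syntheses.
- Comparison: the chosen route sets C4a' early under catalyst control and needs only a dechlorination after the key step.

**Alternative 3:** The O1–C2 bond is cut with transposition of the alkene. Precursor A6 is the fully formylated phenol tethered to a cis-fused octalin with a C1'=C2' alkene and a hydrogen on C8a'. Forward, N-(phenylseleno)phthalimide and camphorsulfonic acid give a seleniranium ion, the phenol opens it at the tertiary carbon, and H2O2 then eliminates the selenoxide toward C8a'–H to give A5, which is identical with compound 17.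
- For it: the alkene can only end at C1'=C8a', and the formyl groups are already in place, so no Lewis-acid formylation is needed after the sensitive allylic ether exists. On that point it is stronger than the chosen route.
- Against it: the phenol of A6 is hydrogen-bonded to an ortho formyl group and is a weak nucleophile for a tertiary centre.
- Against it: the spiro configuration is fixed by the face the selenium takes on the octalin and is further tied to the need for selenium to be syn to C8a'–H.
- Against it: H2O2 invites Dakin oxidation of the two electron-rich aryl aldehydes.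
- Against it: A6 has five stereocentres, one of which is destroyed, and needs a long synthesis.
- Comparison: the chosen route reaches the same ring system from an acyclic chain in one operation and accepts a late formylation as the price.

Key step: step 6

Assumption: the sense of induction known for Rh/SEGPHOS arylation of simple coumarins and the usual face-shielding model of diarylprolinol silyl ethers are taken to hold for 1 and for 6 with 7; if either is reversed in practice, the enantiomeric ligand or catalyst is used.

## Route

Step 1
Reactants: 1 5,7-dimethoxycoumarin; 2 phenylboronic acid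
Product: 3 (4S)-5,7-dimethoxy-4-phenylchroman-2-one
Conditions: Rh(acac)(C2H4)2 (3 mol%), (S)-SEGPHOS (3.3 mol%), 2 (5 equiv), dioxane/H2O 10:1, 60 °C
Reagents that add atoms: none
Why: Hayashi–Miyaura asymmetric 1,4-addition: a phenyl complex of monovalent rhodium adds across C3=C4 and the rhodium enolate is protonated by water. The bisphosphine leaves one enantioface open, which should give the (S) centre at C4; excess boronic acid offsets the slower insertion next to the 5-methoxy group.

Step 2
Reactants: 3 (4S)-5,7-dimethoxy-4-phenylchroman-2-one
Product: 4 (3S)-3-(2-hydroxy-4,6-dimethoxyphenyl)-N-methoxy-N-methyl-3-phenylpropanamide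
Conditions: Me(MeO)NH·HCl, AlMe3, CH2Cl2, 0 °C to rt; aq. potassium sodium tartrate
Reagents that add atoms: N,O-dimethylhydroxylamine hydrochloride, CNOC.Cl
Why: Weinreb amidation of an aryl ester: the aluminium amide opens the reactive lactone and frees the phenol. The stereocentre is β to the carbonyl and is not at risk.

Step 3
Reactants: 4 (3S)-3-(2-hydroxy-4,6-dimethoxyphenyl)-N-methoxy-N-methyl-3-phenylpropanamide; 5 vinylmagnesium bromide
Product: 6 (5S)-5-(2-hydroxy-4,6-dimethoxyphenyl)-5-phenylpent-1-en-3-one
Conditions: CH2=CHMgBr (3.5 equiv), THF, −78 to 0 °C; poured into cold 1 M HCl/Et2O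
Reagents that add atoms: none
Why: Weinreb ketone synthesis: one equivalent of Grignard reagent deprotonates the phenol and the chelated tetrahedral adduct prevents a second addition. The inverse acidic quench keeps the released N,O-dimethylhydroxylamine protonated so that it cannot add to the enone; 6 may close reversibly onto its phenol and is used at once.

Step 4
Reactants: 6 (5S)-5-(2-hydroxy-4,6-dimethoxyphenyl)-5-phenylpent-1-en-3-one; 7 (R)-citronellal
Product: 8 (2R,7S)-7-(2-hydroxy-4,6-dimethoxyphenyl)-2-[(2R)-6-methylhept-5-en-2-yl]-5-oxo-7-phenylheptanal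
Conditions: (R)-2-[diphenyl(trimethylsilyloxy)methyl]pyrrolidine (10 mol%), 4-nitrophenol (20 mol%), 7 (1.5 equiv), CH2Cl2, 4 °C
Reagents that add atoms: none
Why: Enamine-catalysed Michael addition of an aldehyde to a vinyl ketone: the E-enamine of 7 reacts on the face away from the CPh2OSiMe3 group. With the (R)-catalyst this should give the (R) centre α to the aldehyde under catalyst control, the citronellal methyl centre being untouched.

Step 5
Reactants: 8 (2R,7S)-7-(2-hydroxy-4,6-dimethoxyphenyl)-2-[(2R)-6-methylhept-5-en-2-yl]-5-oxo-7-phenylheptanal
Product: 9 (1S,6R,7R)-6-ethynyl-1-(2-hydroxy-4,6-dimethoxyphenyl)-7,11-dimethyl-1-phenyldodec-10-en-3-one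
Conditions: dimethyl (1-diazo-2-oxopropyl)phosphonate, K2CO3 (3 equiv), MeOH, 0 °C to rt; aq. NH4Cl
Reagents that add atoms: dimethyl (1-diazo-2-oxopropyl)phosphonate, CC(=O)C(=[N+]=[N-])P(=O)(OC)OC
Why: Seyferth–Gilbert homologation in the Ohira–Bestmann form: the diazophosphonate anion adds to the aldehyde much faster than to the ketone, and loss of phosphate and nitrogen with a 1,2-hydrogen shift gives the terminal alkyne. Carbonate at 0 °C is mild enough that the centre α to the aldehyde should be kept.

Step 6
Reactants: 9 (1S,6R,7R)-6-ethynyl-1-(2-hydroxy-4,6-dimethoxyphenyl)-7,11-dimethyl-1-phenyldodec-10-en-3-one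
Product: 14 (2S,4S,4a'R,5'R,8'R)-8'-(2-chloropropan-2-yl)-5,7-dimethoxy-5'-methyl-4-phenyl-3',4',4a',5',6',7'-hexahydro-8'H-spiro[chromane-2,2'-naphthalene], via 2-chromanol hemiketal 10 (not isolated), via chromanyl oxocarbenium ion 11 (not isolated), via ring B vinyl cation 12 (not isolated), via tertiary alkyl cation 13 (not isolated)
Conditions: SnCl4 (2 equiv), CH2Cl2 (0.005 M), −78 to −40 °C; aq. NaHCO3
Reagents that add atoms: tin tetrachloride, Cl[Sn](Cl)(Cl)Cl
Why: Proposed new method: SnCl4 closes 9 to hemiketal 10 (ring C, 6-exo-trig) and ionises it to oxocarbenium ion 11; the terminal alkyne carbon adds to C2 (6-endo-dig, the only Markovnikov mode) to close ring B as vinyl cation 12, whose in-plane empty orbital at C8a' is taken by the prenyl CH (6-exo-trig) to close ring A as tertiary cation 13, and chloride from the stannate ion pair gives 14. The closest known reaction types are alkyne Prins cyclisations of oxocarbenium ions, which normally end with halide capture of the vinyl cation, and cation–olefin polycyclisations ending on a trisubstituted alkene; a three-ring relay through an alkyne from a ketone-derived chromanyl cation has not been shown. The spiro centre C2 is controlled by C4: the phenyl group should sit pseudoaxial to avoid the peri 5-methoxy group and the alkyne should add to the opposite face, as hydride does in silane reductions of 4-aryl-2-chromanols, so the alkenyl arm ends trans to phenyl. That face is also the one reached through the ring B chair that keeps the C4a' side chain equatorial and puts the small ring C oxygen, not the C3 methylene, axial, so the two resident centres act in the same direction. C8' is set in the ring A closure: attack in the plane of the vinyl cation makes the ring B bond at C4a' equatorial on ring A, so the cis methyl at C5' is axial in the chair, and the bulky cationic CMe2 terminus is expected to take the axial site at C8' to avoid A(1,3) strain with the C1' hydrogen, which places it trans to methyl as required. The step needs chemoselectivity between the two π-nucleophiles, and ring size secures it, since the prenyl alkene could reach C2 only through an eight-membered ring. It also needs the vinyl cation to be taken by the tethered alkene faster than by chloride, and the tertiary cation to be quenched before the C8' hydrogen shifts; neither is proven, and low temperature, high dilution and a non-polar solvent are chosen to favour both.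

Step 7
Reactants: 14 (2S,4S,4a'R,5'R,8'R)-8'-(2-chloropropan-2-yl)-5,7-dimethoxy-5'-methyl-4-phenyl-3',4',4a',5',6',7'-hexahydro-8'H-spiro[chromane-2,2'-naphthalene]
Product: 15 (2S,4S,4a'R,5'R,8'S)-5,7-dimethoxy-5'-methyl-4-phenyl-8'-(propan-2-yl)-3',4',4a',5',6',7'-hexahydro-8'H-spiro[chromane-2,2'-naphthalene]
Conditions: (Me3Si)3SiH (1.5 equiv), AIBN (cat.), toluene, 80 °C
Reagents that add atoms: none
Why: Radical chain dehalogenation: the silyl radical abstracts chlorine and the tertiary radical takes hydrogen from Si–H faster than it can close onto the ring B alkene. The neutral conditions spare the allylic ether and no stereocentre is involved; the descriptor at C8' changes only because chlorine is lost.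

Step 8
Reactants: 15 (2S,4S,4a'R,5'R,8'S)-5,7-dimethoxy-5'-methyl-4-phenyl-8'-(propan-2-yl)-3',4',4a',5',6',7'-hexahydro-8'H-spiro[chromane-2,2'-naphthalene]
Product: 17 (2S,4S,4a'R,5'R,8'S)-5,7-dimethoxy-5'-methyl-4-phenyl-8'-(propan-2-yl)-3',4',4a',5',6',7'-hexahydro-8'H-spiro[chromane-2,2'-naphthalene]-6,8-dicarbaldehyde, via bis(chloromethoxymethyl) arene 16 (not isolated)
Conditions: Cl2CHOMe (5 equiv), TiCl4 (5 equiv), CH2Cl2, −78 to −30 °C; ice-water
Reagents that add atoms: dichloromethyl methyl ether, COC(Cl)Cl; water, O
Why: Rieche formylation, twice: C6 and C8 are the only free positions of a 1,3,5-trioxygenated arene and each is ortho or para to all three oxygens. The α-chloro ethers 16 are hydrolysed on work-up, and the low temperature is meant to keep the Lewis acid from ionising the C2–O1 bond.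

Step 9
Reactants: 17 (2S,4S,4a'R,5'R,8'S)-5,7-dimethoxy-5'-methyl-4-phenyl-8'-(propan-2-yl)-3',4',4a',5',6',7'-hexahydro-8'H-spiro[chromane-2,2'-naphthalene]-6,8-dicarbaldehyde
Product: 18 Guajadial D, (2S,4S,4a'R,5'R,8'S)-5,7-dihydroxy-5'-methyl-4-phenyl-8'-(propan-2-yl)-3',4',4a',5',6',7'-hexahydro-8'H-spiro[chromane-2,2'-naphthalene]-6,8-dicarbaldehyde
Conditions: NaSEt (6 equiv), DMF, 90 °C; then 1 M HCl, 0 °C
Reagents that add atoms: none
Why: Nucleophilic O-demethylation: thiolate attacks each methyl carbon by SN2, and both aryloxide leaving groups are stabilised by ortho formyl groups. The tertiary C2 cannot undergo SN2 and no Lewis acid is present, so the allylic ether should survive; thiolate addition to the aldehydes is reversible and is undone by the acid work-up.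

## Compound list

1 | 5,7-dimethoxycoumarin | COc1cc(OC)c2ccc(=O)oc2c1 | starting material
2 | phenylboronic acid | OB(O)c1ccccc1 | starting material
3 | (4S)-5,7-dimethoxy-4-phenylchroman-2-one | O=C1C[C@@H](c2ccccc2)c2c(OC)cc(OC)cc2O1 | intermediate
4 | (3S)-3-(2-hydroxy-4,6-dimethoxyphenyl)-N-methoxy-N-methyl-3-phenylpropanamide | CON(C)C(=O)C[C@@H](c1ccccc1)c1c(OC)cc(OC)cc1O | intermediate
5 | vinylmagnesium bromide | C=C[Mg]Br | starting material
6 | (5S)-5-(2-hydroxy-4,6-dimethoxyphenyl)-5-phenylpent-1-en-3-one | C=CC(=O)C[C@@H](c1ccccc1)c1c(OC)cc(OC)cc1O | intermediate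
7 | (R)-citronellal, (3R)-3,7-dimethyloct-6-enal | CC(C)=CCC[C@@H](C)CC=O | starting material
8 | (2R,7S)-7-(2-hydroxy-4,6-dimethoxyphenyl)-2-[(2R)-6-methylhept-5-en-2-yl]-5-oxo-7-phenylheptanal | CC(C)=CCC[C@@H](C)[C@H](C=O)CCC(=O)C[C@@H](c1ccccc1)c1c(OC)cc(OC)cc1O | intermediate
9 | (1S,6R,7R)-6-ethynyl-1-(2-hydroxy-4,6-dimethoxyphenyl)-7,11-dimethyl-1-phenyldodec-10-en-3-one | CC(C)=CCC[C@@H](C)[C@H](C#C)CCC(=O)C[C@@H](c1ccccc1)c1c(OC)cc(OC)cc1O | intermediate
10 | (4S)-2-[(3R,4R)-3-ethynyl-4,8-dimethylnon-7-en-1-yl]-5,7-dimethoxy-4-phenylchroman-2-ol, both C2 epimers | CC(C)=CCC[C@@H](C)[C@H](C#C)CCC1(O)C[C@@H](c2ccccc2)c2c(OC)cc(OC)cc2O1 | intermediate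
11 | chromanyl oxocarbenium ion of 10 (O1=C2 cation, stannate counter-ion) | CC(C)=CCC[C@@H](C)[C@H](C#C)CCC1C[C@@H](c2ccccc2)c2c(OC)cc(OC)cc2[O+]=1 | intermediate
12 | ring B vinyl cation: 5,7-dimethoxy-4-phenylspiro[chromane-2,1'-cyclohex-2'-ene] with the charge on C3' and the (2R)-6-methylhept-5-en-2-yl chain on C4' | CC(C)=CCC[C@@H](C)[C@H]1CC[C@@]2(C=[C+]1)C[C@@H](c1ccccc1)c1c(OC)cc(OC)cc1O2 | intermediate
13 | tertiary cation: the propan-2-ylium ion on C8' of the closed spiro skeleton of 14 | C[C+](C)[C@@H]1CC[C@@H](C)[C@H]2CC[C@@]3(C=C12)C[C@@H](c1ccccc1)c1c(OC)cc(OC)cc1O3 | intermediate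
14 | (2S,4S,4a'R,5'R,8'R)-8'-(2-chloropropan-2-yl)-5,7-dimethoxy-5'-methyl-4-phenyl-3',4',4a',5',6',7'-hexahydro-8'H-spiro[chromane-2,2'-naphthalene] | CC(C)(Cl)[C@@H]1CC[C@@H](C)[C@H]2CC[C@@]3(C=C12)C[C@@H](c1ccccc1)c1c(OC)cc(OC)cc1O3 | intermediate
15 | (2S,4S,4a'R,5'R,8'S)-5,7-dimethoxy-5'-methyl-4-phenyl-8'-(propan-2-yl)-3',4',4a',5',6',7'-hexahydro-8'H-spiro[chromane-2,2'-naphthalene] | CC(C)[C@@H]1CC[C@@H](C)[C@H]2CC[C@@]3(C=C12)C[C@@H](c1ccccc1)c1c(OC)cc(OC)cc1O3 | intermediate
16 | 6,8-bis[chloro(methoxy)methyl] derivative of 15 | CC(C)[C@@H]1CC[C@@H](C)[C@H]2CC[C@@]3(C=C12)C[C@@H](c1ccccc1)c1c(OC)c(C(Cl)OC)c(OC)c(C(Cl)OC)c1O3 | intermediate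
17 | (2S,4S,4a'R,5'R,8'S)-5,7-dimethoxy-5'-methyl-4-phenyl-8'-(propan-2-yl)-3',4',4a',5',6',7'-hexahydro-8'H-spiro[chromane-2,2'-naphthalene]-6,8-dicarbaldehyde | CC(C)[C@@H]1CC[C@@H](C)[C@H]2CC[C@@]3(C=C12)C[C@@H](c1ccccc1)c1c(OC)c(C=O)c(OC)c(C=O)c1O3 | intermediate
18 | Guajadial D | CC(C)[C@@H]1CC[C@@H](C)[C@H]2CC[C@@]3(C=C12)C[C@@H](c1ccccc1)c1c(O)c(C=O)c(O)c(C=O)c1O3 | target

## Step count and uncertain steps

Total step count: 9. Longest linear sequence: 9 steps (1 to 18); 2, 5 and 7 enter as purchased.

**Step 6 (key step, new as a cascade).**
- What may go wrong: capture of the ring B vinyl cation by chloride before the prenyl alkene reacts, which is the usual end of an alkyne Prins cyclisation; a 1,2-hydride shift or proton loss at the tertiary cation stage, which would erase the C8' configuration; proton loss from the oxocarbenium ion; intermolecular arylation by the electron-rich arene; hydrochlorination of the prenyl group; and poor facial selectivity in the ring A closure.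
- Fallback by known reaction types: the cascade is divided. From 9, SnBr4 in CH2Cl2 at −78 °C should stop after ring B by bromide capture, giving the vinyl bromide (4S)-3'-bromo-5,7-dimethoxy-4'-[(2R)-6-methylhept-5-en-2-yl]-4-phenylspiro[chromane-2,1'-cyclohex-2'-ene] F1. Bu3SnH and AIBN in benzene at 80 °C under slow addition would then close ring A by 6-exo-trig vinyl radical cyclisation onto the prenyl CH. The tertiary radical, which cannot undergo a hydride shift, is reduced by the tin hydride, so the route is rejoined at 15 and 14 is skipped.

**Step 5.**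
- What may go wrong: base-mediated intramolecular aldol condensation of the 1,5-keto aldehyde and epimerisation α to the aldehyde during the carbonate-mediated homologation.
- Fallback: the ketone is masked before any strong base is used. From 8, CBr4, PPh3 and Zn in CH2Cl2 at 0 °C convert only the aldehyde into the dibromoalkene (1S,6R,7R)-6-(2,2-dibromoethenyl)-1-(2-hydroxy-4,6-dimethoxyphenyl)-7,11-dimethyl-1-phenyldodec-10-en-3-one F2. CH(OMe)3, MeOH and pyridinium tosylate close ketone and phenol to the mixed methyl ketal (4S)-2-[(3R,4R)-3-(2,2-dibromoethenyl)-4,8-dimethylnon-7-en-1-yl]-2,5,7-trimethoxy-4-phenylchromane F3. n-BuLi (2.2 equiv) in THF at −78 °C gives the alkyne (4S)-2-[(3R,4R)-3-ethynyl-4,8-dimethylnon-7-en-1-yl]-2,5,7-trimethoxy-4-phenylchromane F4 (Corey–Fuchs sequence). Pyridinium tosylate in wet acetone returns 9; F4 could also be ionised directly by SnCl4.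

**Step 8.**
- What may go wrong: ionisation of the tertiary allylic C2–O1 bond by TiCl4, with ring opening or epimerisation at C2; an incomplete second formylation; and attack of the electrophile on the ring B alkene.
- Fallback without a Lewis acid: from 15, NBS (2.1 equiv) in MeCN at 0 °C should brominate both free arene positions to give the 6,8-dibromo derivative of 15 F5. t-BuLi (4.4 equiv) in THF at −78 °C followed by DMF and aqueous NH4Cl gives 17.

**Step 9.**
- What may go wrong: a stalled second demethylation once the first phenolate has formed, or thermal ionisation of the allylic ether with the formylated aryloxide as leaving group.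
- Fallback with the order of the last two steps reversed: from 15, NaSEt in DMF at 140 °C removes both methyl groups while the aryloxide is still a poor leaving group, giving (2S,4S,4a'R,5'R,8'S)-5'-methyl-4-phenyl-8'-(propan-2-yl)-3',4',4a',5',6',7'-hexahydro-8'H-spiro[chromane-2,2'-naphthalene]-5,7-diol F6. Vilsmeier–Haack diformylation of the free diphenol (POCl3, DMF, 0 °C, then aqueous NaOAc) gives 18 directly.

**Step 3.**
- What may go wrong: conjugate addition of the released N,O-dimethylhydroxylamine to the vinyl ketone and oligomerisation of 6 during work-up.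
- Fallback without the amide: from 3, i-Bu2AlH in CH2Cl2 at −78 °C gives the lactol (4S)-5,7-dimethoxy-4-phenylchroman-2-ol F7. Vinylmagnesium bromide (3 equiv) in THF at 0 °C opens it to the allylic alcohol (5S)-5-(2-hydroxy-4,6-dimethoxyphenyl)-5-phenylpent-1-en-3-ol F8. MnO2 in CH2Cl2 oxidises only the allylic alcohol and gives 6.

## Further compounds

F1 | step 6 | (4S)-3'-bromo-5,7-dimethoxy-4'-[(2R)-6-methylhept-5-en-2-yl]-4-phenylspiro[chromane-2,1'-cyclohex-2'-ene] | CC(C)=CCC[C@@H](C)[C@H]1CC[C@@]2(C=C1Br)C[C@@H](c1ccccc1)c1c(OC)cc(OC)cc1O2
F2 | step 5 | (1S,6R,7R)-6-(2,2-dibromoethenyl)-1-(2-hydroxy-4,6-dimethoxyphenyl)-7,11-dimethyl-1-phenyldodec-10-en-3-one | CC(C)=CCC[C@@H](C)[C@H](C=C(Br)Br)CCC(=O)C[C@@H](c1ccccc1)c1c(OC)cc(OC)cc1O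
F3 | step 5 | (4S)-2-[(3R,4R)-3-(2,2-dibromoethenyl)-4,8-dimethylnon-7-en-1-yl]-2,5,7-trimethoxy-4-phenylchromane | CC(C)=CCC[C@@H](C)[C@H](C=C(Br)Br)CCC1(OC)C[C@@H](c2ccccc2)c2c(OC)cc(OC)cc2O1
F4 | step 5 | (4S)-2-[(3R,4R)-3-ethynyl-4,8-dimethylnon-7-en-1-yl]-2,5,7-trimethoxy-4-phenylchromane | CC(C)=CCC[C@@H](C)[C@H](C#C)CCC1(OC)C[C@@H](c2ccccc2)c2c(OC)cc(OC)cc2O1
F5 | step 8 | 6,8-dibromo derivative of 15 | CC(C)[C@@H]1CC[C@@H](C)[C@H]2CC[C@@]3(C=C12)C[C@@H](c1ccccc1)c1c(OC)c(Br)c(OC)c(Br)c1O3
F6 | step 9 | (2S,4S,4a'R,5'R,8'S)-5'-methyl-4-phenyl-8'-(propan-2-yl)-3',4',4a',5',6',7'-hexahydro-8'H-spiro[chromane-2,2'-naphthalene]-5,7-diol | CC(C)[C@@H]1CC[C@@H](C)[C@H]2CC[C@@]3(C=C12)C[C@@H](c1ccccc1)c1c(O)cc(O)cc1O3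
F7 | step 3 | (4S)-5,7-dimethoxy-4-phenylchroman-2-ol | OC1C[C@@H](c2ccccc2)c2c(OC)cc(OC)cc2O1
F8 | step 3 | (5S)-5-(2-hydroxy-4,6-dimethoxyphenyl)-5-phenylpent-1-en-3-ol | C=CC(O)C[C@@H](c1ccccc1)c1c(OC)cc(OC)cc1O
A1 | alternative 1 | spiro 2H-chromene dimethyl ether | CC(C)[C@@H]1CC[C@@H](C)[C@H]2CC[C@@]3(C=C12)C=Cc1c(OC)cc(OC)cc1O3
A2 | alternative 1 | bicyclic dienal, 2-[(4aR,5R,8S)-5-methyl-8-(propan-2-yl)-4,4a,5,6,7,8-hexahydronaphthalen-2(3H)-ylidene]acetaldehyde | CC(C)[C@@H]1CC[C@@H](C)[C@H]2CCC(=CC=O)C=C12
A3 | alternative 2 | spiro cyclohexa-2,4-dienone | CC(C)[C@@H]1CC[C@@H](C)C2=C1C(=O)[C@]1(C=C2)C[C@@H](c2ccccc2)c2c(OC)cc(OC)cc2O1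
A4 | alternative 2 | tetralin catechol mono-aryl ether with the (S)-2,2-diarylethyl mesylate | CC(C)[C@@H]1CC[C@@H](C)c2ccc(Oc3cc(OC)cc(OC)c3[C@@H](COS(C)(=O)=O)c3ccccc3)c(O)c21
A5 | alternative 3 | target as its di-O-methyl ether (identical with 17) | CC(C)[C@@H]1CC[C@@H](C)[C@H]2CC[C@@]3(C=C12)C[C@@H](c1ccccc1)c1c(OC)c(C=O)c(OC)c(C=O)c1O3
A6 | alternative 3 | diformyl phenol tethered to the cis-fused octalin | CC(C)[C@@H]1CC[C@@H](C)[C@H]2CCC(C[C@@H](c3ccccc3)c3c(OC)c(C=O)c(OC)c(C=O)c3O)=C[C@@H]12
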